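(Readings and results are simulated with made-up constants.)

Read the L peak as the progress of a flask and the hot flasks will mislead you. By 6.00 h alder read L of 10.0%, less than the 13.1% of its D that was missing, and L to Z is among the steps under discussion.

common to all: D 11 mM
- ash: X 7.4 mM; E 22 µM; temperature 15 °C; run made earlier
- alder: X 16 mM; E 22 µM; temperature 50 °C; run made earlier
- birch: X 11 mM; E 33 µM; temperature 15 °C; run made earlier
- dawn: X 11.0 mM; E 22 µM; temperature 20 °C; time 25 h
- midnight: X 11.0 mM; E 22 µM; temperature 80 °C; time 25 h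
- spring: X 11.0 mM; E 22 µM; temperature 60 °C; time 25 h
- dusk: X 11.0 mM; E 22 µM; temperature 40 °C; time 25 h

- ash (time / h: L / %, D / %): 2.50: 0, 98.9; 4.00: 0.1, 99.5; 6.00: 0.4, 99.5; 10.0: 0.6, 99.3; 20.0: 1.7, 98.0; 30.0: 2.1, 97.6
- alder (time / h: L / %, D / %): 0.500: 0.7, 98.8; 0.833: 2.0, 98.8; 1.33: 3.6, 97.2; 2.50: 5.1, 94.5; 5.00: 8.9, 89.8; 6.00: 10.0, 86.9
- birch (time / h: L / %, D / %): 2.50: 1.0, 99.4; 8.00: 0.8, 99.1; 15.0: 1.8, 97.8; 20.0: 2.6, 97.3; 30.0: 3.8, 95.6

(scatter of a reading: 0.5 percentage points)

- steps under discussion: D + E <-> G; G -> E + L; X + E <-> Q; Q -> E + J; L -> Z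

1. which flask leads in amount of L, in percent of the D charged ("all alike" within 1.5 percentage points) (dawn / midnight / spring / dusk / all alike)
2. how much L is there at the end, in percent of the D charged: dawn
3. how much L is there at the end, in percent of the D charged: midnight
4. how much L is there at the end, in percent of the D charged: spring
5. how much L is there at the end, in percent of the D charged: dusk

What do you read instead? D left, in logarithms. Take the common logarithm of charged over left and divide by the time. A pseudo-first-order loss gives a steady figure there.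

Values? Ash at its last reading gives 3.52 × 10⁻⁴ h⁻¹. Alder gives 0.0102 h⁻¹. That is 1.46 decades across the span of temperature between them. X differs between these runs, and I set that aside.

Does E count? Birch lost 4.40% where ash lost 2.40%, on 1.50 times the E. X differs here too, 11 mM against 7.4 mM. With the scatter on such small losses, I take the burn as proportional to E, and that is an assumption.

And dusk? It lies 0.286 of the span below alder. So my reckoning gives dusk 0.00389 h⁻¹: that is the burn, decades of D lost per hour. Over 25 h my reckoning has dusk keep 79.9% of its D.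

Then does the hotter flask lead? Not by this. Spring, reckoned the same way, keeps 21.7% of its D, and midnight burns 4.54 decades. Alder's L reading stood 3.1 percentage points below the D missing, and hot L may go on to Z, so I put dusk ahead by judgement.

Your span ends at 50 °C? Yes. Above it the line is an extrapolation.

The forecast names dusk, with L of 15% there, 8% in spring, 3.4% in dawn and 0.3% in midnight. Among its grounds: “so the rate scales with E”.

The flasks give dusk 19.2%, spring 5.68%, dawn 3.80% and midnight 0%. With E at 28.7 µM, dusk's L has moved 5 points, and the forecast's range for dusk ends at 21%.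

    D + E ⇌ G (K = 100 M⁻¹, k = 7200 M⁻¹ h⁻¹, Ea = 68.0 kJ mol⁻¹, ΔH = −51.0 kJ mol⁻¹)
    G → E + L (k = 160 h⁻¹, Ea = 94.0 kJ mol⁻¹)
    X + E ⇌ Q (K = 64.0 M⁻¹, k = 20000 M⁻¹ h⁻¹, Ea = 52.0 kJ mol⁻¹, ΔH = 5.00 kJ mol⁻¹)
    Q → E + J (k = 26.0 h⁻¹, Ea = 97.0 kJ mol⁻¹)
    L → Z (k = 0.320 h⁻¹, Ea = 113 kJ mol⁻¹)
    (constants at 60 °C)

Dusk kept 74.3% of its D, a burn of 0.00516 h⁻¹ against my 0.00389 h⁻¹. The neighbouring flask is dusk with 0.055 mM of E, 2.50 times the charge. Scaling the burn by that factor gives 0.322 decades over 25 h, so 47.6% of the D should remain. That neighbour holds 45.2% of its D at the end, with Z at 14.5% and L at 40.2%.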